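The pitfall in repeating these runs is to read a last value as the full yield of G with L: the summer run stands at 0.0667 M of E at 19 h, from 0.120 M of G.

| flask | G | L | E | time |
|---|---|---|---|---|
| summer | 0.120 M | 0.144 M |  |  |
| winter | 0.120 M | 0.0720 M |  |  |
| dusk | 0.0600 M | 0.144 M |  |  |
| dawn | 0.120 M | 0.144 M | 0.0360 M | 19 h |

| run | time / h | [E] / M |
|---|---|---|
| summer run | 2.7 | 0.0299 |
| summer run | 5.4 | 0.0436 |
| summer run | 8.1 | 0.0534 |
| summer run | 11 | 0.0574 |
| summer run | 14 | 0.0624 |
| summer run | 16 | 0.0628 |
| summer run | 19 | 0.0667 |
| winter run | 2.7 | 0.0174 |
| winter run | 5.4 | 0.0259 |
| winter run | 8.1 | 0.0293 |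
| winter run | 11 | 0.0350 |
| winter run | 14 | 0.0375 |
| winter run | 16 | 0.0387 |
| winter run | 19 | 0.0391 |
| dusk run | 2.7 | 0.0148 |
| dusk run | 5.4 | 0.0243 |
| dusk run | 8.1 | 0.0277 |
| dusk run | 11 | 0.0336 |
| dusk run | 14 | 0.0350 |
| dusk run | 16 | 0.0340 |
| dusk run | 19 | 0.0367 |

(each reading ± 0.001 M)

- reaction order in [G] at the outset, round the charge of the summer run, defined at two percent of the G turned into E (one fixed amount of E, the same in the runs compared)
- reaction order in [L] at the outset, round the charge of the summer run, defined at two percent of the G turned into E
- E in the dawn run at 19 h, as a share of the G charged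
- which of these the readings show (the substrate is lost by itself / two substrates go astray together / the product reacts on with the second partner / the second partner is lost in pairs / the product binds the substrate)

- Overall: G + L -> E.
- Constant volume, constant temperature.
- "The second partner" is L.
- An order is taken over about fifteen percent of the charge, up and down.
- A share of E counts the E that was charged too.

At the first reading, 2.7 h, halving L leaves 0.582 of the summer E, and halving G leaves 0.495. So I put the order in L below one and the order in G near one, though the E of the summer run already equals 24.9% of its G at that reading, which is well past the outset.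

For the dawn run I carry one quantity, the made share, 55.6%: the E made by 19 h per G charged, with G the limiting reagent in the summer run. The dawn run has the summer charges of G and L, so I treat its charged E as a correction, 30.0% of the G, and add it to the made share. That gives 85.6%, give or take 0.833% from one reading, and it assumes that charged E stays inert, which no run has tested.

The forecast gives orders of 1 in G and 1 in L, 85.6% for the dawn run (from 82% to 88%) and two substrates go astray together, on the ground that “added E should change nothing”.

The flask gives 83.9% for the dawn run, orders of 0.83 in G and 0.76 in L, and the substrate is lost by itself.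

    G + L ⇌ Z, settled at all times (4.740 M⁻¹)
    G + L → E (1.620 M⁻¹ h⁻¹)
    G → Dz (0.1181 h⁻¹)

Taking the charged share off the dawn run leaves 53.9% made by 19 h. The E made reaches 0.5 of the G charged at 8.54 h in the dusk run and at 12.2 h in the summer run. Applied to the dusk charge, the made share gives 0.0333 M, but the dusk run reads more, 0.0367 M at 19 h, which is 61.2% of its G.

All runs were computed with constants of no real substance.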